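## Structural features

The target is a C24 carboxylic acid, numbered here from the carboxyl carbon C1 to the terminal methylene C24, in which a 1,2-dioxane and an oxolane are joined directly through the C6–C7 bond. The dioxane holds C3–C6 with the O–O bridge between C3 and C6; C3 carries the CH2CO2H arm, C6 carries the oxolane, and the two substituents are trans (3R,6R). The oxolane spans C7–C10 and is 2,5-trans (7S,10R), and the vicinal oxygen-bearing pair C6/C7 is erythro. From C10 a six-methylene spacer leads to a (17Z,19E)-diene and, two methylenes further on, to the terminal C23=C24 vinyl group. The O–O bond is the fragile element: it does not survive hydrogenation, phosphines, ylides, hydrides or strong base (fragmentation through C3–H or C6–H). The triene in turn is sensitive to hydrogen, to metathesis catalysts and to isomerisation. The real difficulty is to make two secondary C–O(O) bonds of defined configuration, one of them next to the oxolane, late and under conditions the triene tolerates, while four stereocentres on two rings are each fixed independently. The key step exploits the 1,4-relationship of the peroxide-bearing carbons: C3, C4, C5 and C6 are the four carbons of a but-2-ene-1,4-diol, so the two carbinols can be tied through O–Si–O in a seven-membered 1,3-dioxa-2-silacycloheptene and C4=C5 made by ring-closing metathesis.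

## Logic of the disconnections

33 is traced to 31 and then to 30 without cutting a skeletal bond: only the C1 oxidation level and the C1–O–Si bond change. C1 is kept as a silyl ether until the end because a C1 carbonyl would make a C3 leaving group eliminate, and because fluoride removes silicon without touching O–O. The forward demand is an oxidation that takes the C1 alcohol to the acid faster than the intermediate 32 can lose the β-peroxide, and that ignores the triene.

30 is cut at O–C3 and O–C6, which leads to 28 and its parent 27. Both C–O bonds are to be made by substitution with inversion, so 27 must carry C3 and C6 as the epimers of the target centres (3S,6S). The gain is that the peroxide comes last from the simplest O–O donor and the problem becomes a 1,4-diol. The demand is two secondary displacements, one beside the oxolane, that must outrun elimination in a basic medium.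

27 is traced to 26 by cutting two Si–O bonds. The silicon bridge that templated the ring closure is kept as the diol protecting group while the side chain is built, which saves a protection step. The demand is that the bridge can be removed without loss of the C1 silyl ether; this is why C1 carries a tert-butyldiphenylsilyl group and not an ester or a smaller silyl group.

26 is cut at C17=C18 into 21 and 24, and 24 at C19=C20 into 22 and 23. The triene cannot pass through metathesis or hydrogenation, so it is attached after both. The polarity is chosen with the phosphorus on C17 and the (E)-enal as partner, because a non-stabilised ylide gives the Z alkene reliably whereas an allylic ylide would not. The demand is Z-selective olefination in the presence of the silicon bridge.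

21 goes back through 20 and 19 to 18: C17–P, C17–I and C17–O exchanges, saturation of C4–C5 and loss of the C17 benzyl group. Benzyl is chosen for C17 so that one hydrogenation does both jobs and so that no fluoride-labile group competes at that terminus. The demand is that hydrogen reduces the ring alkene and the benzyl ether without cleaving the allylic C–O or Si–O bonds.

18 is cut at C4=C5 to give 17. This is the strategic cut: it joins the C1–C4 and C5–C17 halves, and the ring it opens has exactly the C3–C6 connectivity of the later peroxide. The demand is closure of a seven-membered ring between two hindered allylic ethers.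

17 is cut at its two Si–O bonds into 14, 15 and 9. The demand is a mixed, not a symmetrical, bis-ether, which calls for sequential silylation through 16. In 17 the descriptors are C3 (R) and C6 (S); both are the spatial epimers of the target centres, and C3 only keeps the letter R because the vinyl group outranks the C2 branch at this stage.

9 is cut at C5–C6 into 7 and 8, with chelation expected to give the threo carbinol. 7 comes from 6, and 6 from 5 by cutting O–C7, an oxidative ring closure that sets C7 trans to C10. 5 is cut at C11–C12 into 2 and 4 (made from 3), and 2 comes from racemic 1 by resolution; this fixes C10.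

14 comes from racemic 13 by enzymatic resolution. 13 is cut at C3–C4 into 12 and 8, and 12 goes back through 11 to 10.

## Other disconnections considered

Alternative 1: The cut reconnects C3 and C10 as a ring alkene, so that C3–C10 comes from one eight-membered carbocycle, (1S,2S,5Z)-2-[(tert-butyldimethylsilyl)oxy]cyclooct-5-en-1-ol A1.
- Forward key step: ozonolysis with reductive work-up cleaves the alkene; the free C7 hydroxyl captures the C10 aldehyde and gives the lactol (4S)-4-[(tert-butyldimethylsilyl)oxy]-4-[(2S)-5-hydroxyoxolan-2-yl]butanal A2, with C3 left as a free aldehyde.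
- In its favour: the whole C3–C10 backbone comes from a cheap ring with no C–C bond construction, and the two new carbonyls differentiate themselves.
- Against it here: C10 emerges as an anomeric mixture, and the chain would have to be attached through an oxocarbenium ion, where 2,5-trans selectivity is substrate-dependent. C3 still has to be turned into a stereodefined carbinol with C1–C2 attached. A1 needs an asymmetric desymmetrisation of its own, and ozone forces the step to precede every other alkene.
- Comparison: on raw-material cost and on C–C bond count for the core this alternative is the better plan. On the C6/C7 threo pattern the two are equal, since A2 carries the same C6 epimer that 27 needs. The chosen plan should be the better one at C10 (set by cyclisation of a resolved carbinol) and at C3 (fixed before the halves are joined). The step count is not expected to be lower.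

Alternative 2: The cut is at both C–O bonds of the peroxide.
- Forward key step: the bis-mesylate (3S,6S)-1-[(tert-butyldimethylsilyl)oxy]-6-{(2S,5R)-5-[(7Z,9E)-tetradeca-7,9,13-trien-1-yl]oxolan-2-yl}hexane-3,6-diyl dimethanesulfonate A3 reacts with alkaline hydrogen peroxide, first at C3 and then intramolecularly at C6, to give the dioxane tert-butyldimethyl{2-[(3R,6R)-6-{(2S,5R)-5-[(7Z,9E)-tetradeca-7,9,13-trien-1-yl]oxolan-2-yl}-1,2-dioxan-3-yl]ethoxy}silane A4.
- In its favour: O–O comes from the simplest source, late, and both centres are set by stereospecific inversion.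
- Against it: the closure at C6 is hindered and the medium is basic, and as a lead idea it leaves open how the 1,4-diol behind A3 is assembled.
- Comparison: this is a complement more than a rival. The chosen route performs the same event at step 19 on 28, so on mechanism the two are equal. The smaller silyl group of A4 would come off more easily at the end, which is a point for the alternative. It would give less margin when the silicon bridge is cleaved selectively, and the chosen plan adds the answer to the C4–C5 union.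

Alternative 3: The cut is at O–C10 and C10–C11.
- Forward key step: the diazoketone (4S)-1-diazo-4-(prop-2-en-1-yloxy)-5-[(tert-butyldiphenylsilyl)oxy]pentan-2-one A5 with Cu(acac)2 forms a copper carbenoid, which the allyl ether oxygen traps as an oxonium ylide. A [2,3]-shift then moves the allyl group to C10 and gives (2R,5S)-2-(prop-2-en-1-yl)-5-{[(tert-butyldiphenylsilyl)oxy]methyl}oxolan-3-one A6.
- In its favour: this reaction class is known for 2,5-trans selectivity; C7 comes from the chiral pool with no resolution loss; C10 and the first chain bond are made together.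
- Against it here: a diazoketone has to be prepared and handled. The C9 carbonyl of A6 has to be removed afterwards. The allyl group supplies only three chain carbons. The plan says nothing about the peroxide.
- Comparison: on trans selectivity the two are equal, and on stereochemical throughput (no kinetic resolution) the alternative is better. The chosen plan is shorter for the oxolane: 6 is reached from 1 in three steps without an excess carbonyl.

Key step: step 11

Remark on the chemistry: the senses of the two kinetic resolutions (steps 1 and 9) follow the usual empirical models, and the absolute configuration of 2 and 14 is to be confirmed before they are carried on. Atom numbers C1–C24 refer to the target skeleton throughout.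

## Route

Step 1
Reactants: 1 rac-2-(but-3-en-1-yl)oxirane
Product: 2 (2S)-2-(but-3-en-1-yl)oxirane
Conditions: (S,S)-Co(salen)(OAc) (0.5 mol%, trivalent cobalt; salen = N,N'-bis(3,5-di-tert-butylsalicylidene)cyclohexane-1,2-diaminate), H2O (0.55 equiv), neat, 0 °C → rt; distillation
Reagents that add atoms: none
Why: Jacobsen hydrolytic kinetic resolution: the chiral cobalt salen complex activates water and one epoxide enantiomer cooperatively, so the (R)-epoxide is hydrolysed to the diol and (S)-2 is recovered by distillation. The C10 stereocentre of the target originates here.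

Step 2
Reactants: 2 (2S)-2-(but-3-en-1-yl)oxirane; 3 benzyl 6-bromohexyl ether
Product: 5 (5R)-12-(benzyloxy)dodec-1-en-5-ol, via Grignard reagent 4 (not isolated)
Conditions: 3, Mg, THF, rt → 40 °C; then CuI (10 mol%), 2, THF, −30 → 0 °C; aq NH4Cl
Reagents that add atoms: none
Why: Copper-catalysed Grignard opening of a terminal epoxide: the cuprate from 4 attacks the unsubstituted CH2 in an SN2 fashion and forms C11–C12. The C10–O bond is not touched, so the configuration of 2 is carried into 5.

Step 3
Reactants: 5 (5R)-12-(benzyloxy)dodec-1-en-5-ol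
Product: 6 [(2S,5R)-5-[7-(benzyloxy)heptyl]oxolan-2-yl]methanol
Conditions: Co(modp)2 (10 mol%, divalent cobalt; modp = 1-morpholinocarbamoyl-4,4-dimethylpentane-1,3-dionate), O2 (1 atm), t-BuOOH (10 mol%), i-PrOH, 55 °C
Reagents that add atoms: dioxygen, O=O
Why: Mukaiyama aerobic oxidative cyclisation of a pent-4-en-1-ol: cobalt-mediated 5-exo closure of the C10 oxygen onto C7 and oxygenation of C6 give the oxolane methanol. C7 is set trans to C10 because the ring forms through an arrangement with the C10 chain pseudo-equatorial.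

Step 4
Reactants: 6 [(2S,5R)-5-[7-(benzyloxy)heptyl]oxolan-2-yl]methanol
Product: 7 (2S,5R)-5-[7-(benzyloxy)heptyl]oxolane-2-carbaldehyde
Conditions: (COCl)2, DMSO, CH2Cl2, −78 °C; Et3N, −78 → −20 °C; used crude
Reagents that add atoms: none
Why: Swern oxidation: activated DMSO stops at the aldehyde at low temperature. The α-oxygenated C7 centre should not epimerise if 7 is used without chromatography.

Step 5
Reactants: 7 (2S,5R)-5-[7-(benzyloxy)heptyl]oxolane-2-carbaldehyde; 8 vinylmagnesium bromide
Product: 9 (1S)-1-{(2S,5R)-5-[7-(benzyloxy)heptyl]oxolan-2-yl}prop-2-en-1-ol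
Conditions: MgBr2·OEt2 (3 equiv), CH2Cl2, −78 °C; then 8 (THF solution, slow addition), −78 °C; aq NH4Cl
Reagents that add atoms: none
Why: Chelation-controlled Grignard addition (Cram chelate model): magnesium bridges the carbonyl and ring oxygens and vinyl attacks the face away from C8. This should give the threo (6S) carbinol, the C6 epimer of the target centre that the later inversion requires.

Step 6
Reactants: 10 propane-1,3-diol
Product: 11 3-[(tert-butyldiphenylsilyl)oxy]propan-1-ol
Conditions: NaH (1.0 equiv), THF, 0 °C → rt; TBDPSCl (1.0 equiv)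
Reagents that add atoms: tert-butyl(chloro)diphenylsilane, CC(C)(C)[Si](Cl)(c1ccccc1)c1ccccc1
Why: Monosilylation of a symmetrical diol through its sparingly soluble monosodium alkoxide, which is silylated once.

Step 7
Reactants: 11 3-[(tert-butyldiphenylsilyl)oxy]propan-1-ol
Product: 12 3-[(tert-butyldiphenylsilyl)oxy]propanal
Conditions: (COCl)2, DMSO, CH2Cl2, −78 °C; Et3N, −78 → 0 °C
Reagents that add atoms: none
Why: Swern oxidation of a primary alcohol; the mild, non-aqueous conditions avoid β-elimination of the silyloxy group.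

Step 8
Reactants: 12 3-[(tert-butyldiphenylsilyl)oxy]propanal; 8 vinylmagnesium bromide
Product: 13 rac-5-[(tert-butyldiphenylsilyl)oxy]pent-1-en-3-ol
Conditions: 8, THF, −78 → 0 °C; aq NH4Cl
Reagents that add atoms: none
Why: Grignard 1,2-addition to an aldehyde; the product is racemic at C3 and is resolved in the next step.

Step 9
Reactants: 13 rac-5-[(tert-butyldiphenylsilyl)oxy]pent-1-en-3-ol
Product: 14 (3R)-5-[(tert-butyldiphenylsilyl)oxy]pent-1-en-3-ol
Conditions: Novozym 435 (immobilised Candida antarctica lipase B), vinyl acetate, hexane, 30 °C, to just past half conversion; chromatography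
Reagents that add atoms: none
Why: Lipase-catalysed kinetic resolution by irreversible transesterification: by the Kazlauskas rule the enzyme acylates the enantiomer that places vinyl in the small pocket and the silyloxyethyl arm in the large one, which is (S). (R)-14 should therefore be recovered as the free alcohol; this sets C3 as the epimer of the target centre.

Step 10
Reactants: 14 (3R)-5-[(tert-butyldiphenylsilyl)oxy]pent-1-en-3-ol; 15 dichlorodi(propan-2-yl)silane; 9 (1S)-1-{(2S,5R)-5-[7-(benzyloxy)heptyl]oxolan-2-yl}prop-2-en-1-ol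
Product: 17 {[(1S)-1-{(2S,5R)-5-[7-(benzyloxy)heptyl]oxolan-2-yl}prop-2-en-1-yl]oxy}{[(3R)-5-[(tert-butyldiphenylsilyl)oxy]pent-1-en-3-yl]oxy}di(propan-2-yl)silane, via chlorosilyl ether 16 (not isolated)
Conditions: 14 (1.3 equiv), 15 (4 equiv), imidazole, CH2Cl2, 0 °C; excess 15 removed in vacuo; then 9 (1.0 equiv), imidazole, DMAP (cat.), CH2Cl2, rt
Reagents that add atoms: none
Why: Sequential silylation of two different alcohols with a dichlorosilane: excess 15 converts 14 into the monochloride 16 only, and after removal of surplus 15 the remaining Si–Cl bond is displaced by 9. The isopropyl groups slow over-reaction and should make 17 stable to chromatography.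

Step 11
Reactants: 17 {[(1S)-1-{(2S,5R)-5-[7-(benzyloxy)heptyl]oxolan-2-yl}prop-2-en-1-yl]oxy}{[(3R)-5-[(tert-butyldiphenylsilyl)oxy]pent-1-en-3-yl]oxy}di(propan-2-yl)silane
Product: 18 (4S,7R)-4-{(2S,5R)-5-[7-(benzyloxy)heptyl]oxolan-2-yl}-7-{2-[(tert-butyldiphenylsilyl)oxy]ethyl}-2,2-di(propan-2-yl)-4,7-dihydro-1,3,2-dioxasilepine
Conditions: second-generation Grubbs catalyst RuCl2(=CHPh)(PCy3)(SIMes) (5–10 mol%), CH2Cl2 (0.005 M), 40 °C, argon sparge
Reagents that add atoms: none
Why: Ring-closing alkene metathesis on a temporary silicon tether: the ruthenium benzylidene initiates at either terminal vinyl group of 17, the new alkylidene engages the second vinyl group intramolecularly through a ruthenacyclobutane, and cycloreversion releases ethene and forms C4=C5. The closest known reaction type is the ring-closing metathesis of dialkylsilylene bis(allylic ethers) to 4,7-dihydro-1,3,2-dioxasilepines, the established way to a (Z)-but-2-ene-1,4-diol from two different allylic alcohols. The one ring closed is the seven-membered O–Si–O–C3–C4=C5–C6 ring, closed at C4=C5 by metathesis of two terminal alkenes, and in a ring of this size the alkene can only be cis. No stereocentre is created: C3 and C6 come in unchanged from 14 and 9, and since each was made as a single isomer the diol carries no diastereomer problem. The selectivity needed is hetero-coupling of the two allylic partners over homodimerisation and ring closure over oligomerisation; the tether makes the wanted coupling intramolecular, and high dilution with removal of ethene does the rest. The two isopropyl groups on silicon favour the folded conformer and shield the Si–O bonds, and the second-generation catalyst is chosen because both alkenes are allylic, oxygenated and hindered. 17 holds no other alkene, and the benzyl ether, the silyl ether and the oxolane are inert to the catalyst.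

Step 12
Reactants: 18 (4S,7R)-4-{(2S,5R)-5-[7-(benzyloxy)heptyl]oxolan-2-yl}-7-{2-[(tert-butyldiphenylsilyl)oxy]ethyl}-2,2-di(propan-2-yl)-4,7-dihydro-1,3,2-dioxasilepine
Product: 19 7-{(2R,5S)-5-[(4S,7S)-7-{2-[(tert-butyldiphenylsilyl)oxy]ethyl}-2,2-di(propan-2-yl)-1,3,2-dioxasilepan-4-yl]oxolan-2-yl}heptan-1-ol
Conditions: H2 (1 atm), Pd/C (10 wt% Pd), EtOAc, rt
Reagents that add atoms: none
Why: Heterogeneous catalytic hydrogenation: the cis ring alkene is saturated and the C17 benzyl ether is hydrogenolysed in the same operation. Ethyl acetate avoids solvolysis of the silyl groups, and no stereocentre is touched (the C3 descriptor changes to S only because the ranking of its neighbours changes).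

Step 13
Reactants: 19 7-{(2R,5S)-5-[(4S,7S)-7-{2-[(tert-butyldiphenylsilyl)oxy]ethyl}-2,2-di(propan-2-yl)-1,3,2-dioxasilepan-4-yl]oxolan-2-yl}heptan-1-ol
Product: 20 (4S,7S)-7-{2-[(tert-butyldiphenylsilyl)oxy]ethyl}-4-[(2S,5R)-5-(7-iodoheptyl)oxolan-2-yl]-2,2-di(propan-2-yl)-1,3,2-dioxasilepane
Conditions: I2, PPh3, imidazole, CH2Cl2, 0 °C → rt
Reagents that add atoms: iodine, [I][I]
Why: Appel-type iodination: the alkoxyphosphonium ion of the primary C17 alcohol is displaced by iodide; the imidazole buffer protects the silicon bridge.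

Step 14
Reactants: 20 (4S,7S)-7-{2-[(tert-butyldiphenylsilyl)oxy]ethyl}-4-[(2S,5R)-5-(7-iodoheptyl)oxolan-2-yl]-2,2-di(propan-2-yl)-1,3,2-dioxasilepane
Product: 21 {7-[(2R,5S)-5-[(4S,7S)-7-{2-[(tert-butyldiphenylsilyl)oxy]ethyl}-2,2-di(propan-2-yl)-1,3,2-dioxasilepan-4-yl]oxolan-2-yl]heptyl}triphenylphosphonium iodide
Conditions: PPh3 (3 equiv), i-Pr2NEt (0.1 equiv), MeCN, 75 °C
Reagents that add atoms: triphenylphosphine, c1ccc(cc1)P(c1ccccc1)c1ccccc1
Why: Quaternisation of triphenylphosphine by a primary iodide (SN2); a trace of amine scavenges adventitious acid so that the silyl groups survive the heating.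

Step 15
Reactants: 22 pent-4-enal; 23 (triphenylphosphoranylidene)acetaldehyde
Product: 24 (2E)-hepta-2,6-dienal
Conditions: toluene, 80 °C; distillation
Reagents that add atoms: none
Why: Wittig olefination with a stabilised formylmethylene ylide, which is E-selective. A single homologation is expected because the product enal is less electrophilic than the aliphatic aldehyde.

Step 16
Reactants: 21 {7-[(2R,5S)-5-[(4S,7S)-7-{2-[(tert-butyldiphenylsilyl)oxy]ethyl}-2,2-di(propan-2-yl)-1,3,2-dioxasilepan-4-yl]oxolan-2-yl]heptyl}triphenylphosphonium iodide; 24 (2E)-hepta-2,6-dienal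
Product: 26 (4S,7S)-7-{2-[(tert-butyldiphenylsilyl)oxy]ethyl}-2,2-di(propan-2-yl)-4-{(2S,5R)-5-[(7Z,9E)-tetradeca-7,9,13-trien-1-yl]oxolan-2-yl}-1,3,2-dioxasilepane, via phosphorus ylide 25 (not isolated)
Conditions: NaN(SiMe3)2 (1.0 equiv), THF, −78 °C; then 24, −78 °C → rt
Reagents that add atoms: none
Why: Wittig olefination with a non-stabilised ylide under lithium-free conditions: kinetic formation of the cis-oxaphosphetane should give the Z alkene at C17=C18, by 1,2-addition to the enal. The E geometry of C19=C20 is carried over from 24.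

Step 17
Reactants: 26 (4S,7S)-7-{2-[(tert-butyldiphenylsilyl)oxy]ethyl}-2,2-di(propan-2-yl)-4-{(2S,5R)-5-[(7Z,9E)-tetradeca-7,9,13-trien-1-yl]oxolan-2-yl}-1,3,2-dioxasilepane
Product: 27 (3S,6S)-1-[(tert-butyldiphenylsilyl)oxy]-6-{(2S,5R)-5-[(7Z,9E)-tetradeca-7,9,13-trien-1-yl]oxolan-2-yl}hexane-3,6-diol
Conditions: HF·pyridine, pyridine, THF, 0 °C, monitored closely
Reagents that add atoms: none
Why: Fluoride cleavage of a dialkoxysilane: silicon bearing two oxygens and two isopropyl groups is more electrophilic and less shielded than the tert-butyldiphenylsilyl ether, so buffered HF·pyridine should remove only the bridge.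

Step 18
Reactants: 27 (3S,6S)-1-[(tert-butyldiphenylsilyl)oxy]-6-{(2S,5R)-5-[(7Z,9E)-tetradeca-7,9,13-trien-1-yl]oxolan-2-yl}hexane-3,6-diol
Product: 28 (3S,6S)-1-[(tert-butyldiphenylsilyl)oxy]-6-{(2S,5R)-5-[(7Z,9E)-tetradeca-7,9,13-trien-1-yl]oxolan-2-yl}hexane-3,6-diyl dimethanesulfonate
Conditions: MsCl (4 equiv), Et3N, CH2Cl2, −20 → 0 °C
Reagents that add atoms: methanesulfonyl chloride, CS(=O)(=O)Cl
Why: Sulfonylation of both secondary alcohols through sulfene: only O–S bonds form, so C3 and C6 keep their configuration. Excess reagent at low temperature should make the second sulfonylation faster than cyclisation of the mono-mesylate to an oxolane.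

Step 19
Reactants: 28 (3S,6S)-1-[(tert-butyldiphenylsilyl)oxy]-6-{(2S,5R)-5-[(7Z,9E)-tetradeca-7,9,13-trien-1-yl]oxolan-2-yl}hexane-3,6-diyl dimethanesulfonate
Product: 30 tert-butyl{2-[(3R,6R)-6-{(2S,5R)-5-[(7Z,9E)-tetradeca-7,9,13-trien-1-yl]oxolan-2-yl}-1,2-dioxan-3-yl]ethoxy}diphenylsilane, via hydroperoxy mesylate 29 (not isolated)
Conditions: H2O2 (50% aq, large excess), KOH, MeOH/THF, 0 °C → rt
Reagents that add atoms: hydrogen peroxide, OO
Why: Double nucleophilic displacement of a 1,4-bis-mesylate by alkaline hydrogen peroxide: the hydroperoxide anion, an α-effect nucleophile, displaces the less hindered C3 mesylate with inversion to give 29. The derived peroxy anion then closes 6-exo-tet on C6, again with inversion, which should give the trans (3R,6R) dioxane.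

Step 20
Reactants: 30 tert-butyl{2-[(3R,6R)-6-{(2S,5R)-5-[(7Z,9E)-tetradeca-7,9,13-trien-1-yl]oxolan-2-yl}-1,2-dioxan-3-yl]ethoxy}diphenylsilane
Product: 31 2-[(3R,6R)-6-{(2S,5R)-5-[(7Z,9E)-tetradeca-7,9,13-trien-1-yl]oxolan-2-yl}-1,2-dioxan-3-yl]ethan-1-ol
Conditions: Bu4NF, AcOH (1:1), THF, 0 °C → rt
Reagents that add atoms: none
Why: Fluoride desilylation of a primary silyl ether; the acetic acid buffer keeps the medium from becoming basic enough to fragment the peroxide.

Step 21
Reactants: 31 2-[(3R,6R)-6-{(2S,5R)-5-[(7Z,9E)-tetradeca-7,9,13-trien-1-yl]oxolan-2-yl}-1,2-dioxan-3-yl]ethan-1-ol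
Product: 33 2-[(3R,6R)-6-{(2S,5R)-5-[(7Z,9E)-tetradeca-7,9,13-trien-1-yl]oxolan-2-yl}-1,2-dioxan-3-yl]acetic acid, via aldehyde 32 (not isolated)
Conditions: TEMPO (0.2 equiv), PhI(OAc)2 (2.5 equiv), MeCN/H2O (1:1), rt
Reagents that add atoms: water, O
Why: Oxoammonium-mediated oxidation of a primary alcohol to the carboxylic acid through the aldehyde hydrate. The near-neutral aqueous medium oxidises 32 as it forms, and the oxidant does not attack alkenes or dialkyl peroxides.

## Compound list

1 | rac-2-(but-3-en-1-yl)oxirane | C=CCCC1CO1 | starting material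
2 | (2S)-2-(but-3-en-1-yl)oxirane | C=CCC[C@H]1CO1 | intermediate
3 | benzyl 6-bromohexyl ether | BrCCCCCCOCc1ccccc1 | starting material
4 | [6-(benzyloxy)hexyl]magnesium bromide | Br[Mg]CCCCCCOCc1ccccc1 | intermediate
5 | (5R)-12-(benzyloxy)dodec-1-en-5-ol | C=CCC[C@H](O)CCCCCCCOCc1ccccc1 | intermediate
6 | [(2S,5R)-5-[7-(benzyloxy)heptyl]oxolan-2-yl]methanol | c1ccccc1COCCCCCCC[C@@H]2CC[C@@H](CO)O2 | intermediate
7 | (2S,5R)-5-[7-(benzyloxy)heptyl]oxolane-2-carbaldehyde | c1ccccc1COCCCCCCC[C@@H]2CC[C@@H](C=O)O2 | intermediate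
8 | vinylmagnesium bromide | C=C[Mg]Br | starting material
9 | (1S)-1-{(2S,5R)-5-[7-(benzyloxy)heptyl]oxolan-2-yl}prop-2-en-1-ol | c1ccccc1COCCCCCCC[C@@H]2CC[C@@H]([C@H](C=C)O)O2 | intermediate
10 | propane-1,3-diol | OCCCO | starting material
11 | 3-[(tert-butyldiphenylsilyl)oxy]propan-1-ol | OCCCO[Si](c1ccccc1)(c1ccccc1)C(C)(C)C | intermediate
12 | 3-[(tert-butyldiphenylsilyl)oxy]propanal | O=CCCO[Si](c1ccccc1)(c1ccccc1)C(C)(C)C | intermediate
13 | rac-5-[(tert-butyldiphenylsilyl)oxy]pent-1-en-3-ol | C=CC(O)CCO[Si](c1ccccc1)(c1ccccc1)C(C)(C)C | intermediate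
14 | (3R)-5-[(tert-butyldiphenylsilyl)oxy]pent-1-en-3-ol | O[C@@H](C=C)CCO[Si](c1ccccc1)(c1ccccc1)C(C)(C)C | intermediate
15 | dichlorodi(propan-2-yl)silane | CC(C)[Si](Cl)(Cl)C(C)C | starting material
16 | {[(3R)-5-[(tert-butyldiphenylsilyl)oxy]pent-1-en-3-yl]oxy}chlorodi(propan-2-yl)silane | CC(C)[Si](Cl)(C(C)C)O[C@@H](C=C)CCO[Si](c1ccccc1)(c1ccccc1)C(C)(C)C | intermediate
17 | {[(1S)-1-{(2S,5R)-5-[7-(benzyloxy)heptyl]oxolan-2-yl}prop-2-en-1-yl]oxy}{[(3R)-5-[(tert-butyldiphenylsilyl)oxy]pent-1-en-3-yl]oxy}di(propan-2-yl)silane | c1ccccc1COCCCCCCC[C@@H]2CC[C@@H]([C@H](C=C)O[Si](C(C)C)(C(C)C)O[C@@H](C=C)CCO[Si](c3ccccc3)(c3ccccc3)C(C)(C)C)O2 | intermediate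
18 | (4S,7R)-4-{(2S,5R)-5-[7-(benzyloxy)heptyl]oxolan-2-yl}-7-{2-[(tert-butyldiphenylsilyl)oxy]ethyl}-2,2-di(propan-2-yl)-4,7-dihydro-1,3,2-dioxasilepine (ring alkene Z) | c1ccccc1COCCCCCCC[C@@H]2CC[C@@H]([C@@H]3/C=C\[C@@H](CCO[Si](c4ccccc4)(c4ccccc4)C(C)(C)C)O[Si](C(C)C)(C(C)C)O3)O2 | intermediate
19 | 7-{(2R,5S)-5-[(4S,7S)-7-{2-[(tert-butyldiphenylsilyl)oxy]ethyl}-2,2-di(propan-2-yl)-1,3,2-dioxasilepan-4-yl]oxolan-2-yl}heptan-1-ol | OCCCCCCC[C@@H]1CC[C@@H]([C@@H]2CC[C@@H](CCO[Si](c3ccccc3)(c3ccccc3)C(C)(C)C)O[Si](C(C)C)(C(C)C)O2)O1 | intermediate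
20 | (4S,7S)-7-{2-[(tert-butyldiphenylsilyl)oxy]ethyl}-4-[(2S,5R)-5-(7-iodoheptyl)oxolan-2-yl]-2,2-di(propan-2-yl)-1,3,2-dioxasilepane | ICCCCCCC[C@@H]1CC[C@@H]([C@@H]2CC[C@@H](CCO[Si](c3ccccc3)(c3ccccc3)C(C)(C)C)O[Si](C(C)C)(C(C)C)O2)O1 | intermediate
21 | {7-[(2R,5S)-5-[(4S,7S)-7-{2-[(tert-butyldiphenylsilyl)oxy]ethyl}-2,2-di(propan-2-yl)-1,3,2-dioxasilepan-4-yl]oxolan-2-yl]heptyl}triphenylphosphonium iodide | [I-].c1ccccc1[P+](c1ccccc1)(c1ccccc1)CCCCCCC[C@@H]2CC[C@@H]([C@@H]3CC[C@@H](CCO[Si](c4ccccc4)(c4ccccc4)C(C)(C)C)O[Si](C(C)C)(C(C)C)O3)O2 | intermediate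
22 | pent-4-enal | C=CCCC=O | starting material
23 | (triphenylphosphoranylidene)acetaldehyde | O=CC=P(c1ccccc1)(c1ccccc1)c1ccccc1 | starting material
24 | (2E)-hepta-2,6-dienal | C=CCC/C=C/C=O | intermediate
25 | ylide of 21, {7-[(2R,5S)-5-[(4S,7S)-7-{2-[(tert-butyldiphenylsilyl)oxy]ethyl}-2,2-di(propan-2-yl)-1,3,2-dioxasilepan-4-yl]oxolan-2-yl]heptylidene}triphenylphosphorane | c1ccccc1P(c1ccccc1)(c1ccccc1)=CCCCCCC[C@@H]2CC[C@@H]([C@@H]3CC[C@@H](CCO[Si](c4ccccc4)(c4ccccc4)C(C)(C)C)O[Si](C(C)C)(C(C)C)O3)O2 | intermediate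
26 | (4S,7S)-7-{2-[(tert-butyldiphenylsilyl)oxy]ethyl}-2,2-di(propan-2-yl)-4-{(2S,5R)-5-[(7Z,9E)-tetradeca-7,9,13-trien-1-yl]oxolan-2-yl}-1,3,2-dioxasilepane | C=CCC/C=C/C=C\CCCCCC[C@@H]1CC[C@@H]([C@@H]2CC[C@@H](CCO[Si](c3ccccc3)(c3ccccc3)C(C)(C)C)O[Si](C(C)C)(C(C)C)O2)O1 | intermediate
27 | (3S,6S)-1-[(tert-butyldiphenylsilyl)oxy]-6-{(2S,5R)-5-[(7Z,9E)-tetradeca-7,9,13-trien-1-yl]oxolan-2-yl}hexane-3,6-diol | C=CCC/C=C/C=C\CCCCCC[C@@H]1CC[C@@H]([C@@H](O)CC[C@H](O)CCO[Si](c2ccccc2)(c2ccccc2)C(C)(C)C)O1 | intermediate
28 | (3S,6S)-1-[(tert-butyldiphenylsilyl)oxy]-6-{(2S,5R)-5-[(7Z,9E)-tetradeca-7,9,13-trien-1-yl]oxolan-2-yl}hexane-3,6-diyl dimethanesulfonate | C=CCC/C=C/C=C\CCCCCC[C@@H]1CC[C@@H]([C@@H](OS(C)(=O)=O)CC[C@H](OS(C)(=O)=O)CCO[Si](c2ccccc2)(c2ccccc2)C(C)(C)C)O1 | intermediate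
29 | (1S,4R)-6-[(tert-butyldiphenylsilyl)oxy]-4-hydroperoxy-1-{(2S,5R)-5-[(7Z,9E)-tetradeca-7,9,13-trien-1-yl]oxolan-2-yl}hexyl methanesulfonate | C=CCC/C=C/C=C\CCCCCC[C@@H]1CC[C@@H]([C@@H](OS(C)(=O)=O)CC[C@@H](OO)CCO[Si](c2ccccc2)(c2ccccc2)C(C)(C)C)O1 | intermediate
30 | tert-butyl{2-[(3R,6R)-6-{(2S,5R)-5-[(7Z,9E)-tetradeca-7,9,13-trien-1-yl]oxolan-2-yl}-1,2-dioxan-3-yl]ethoxy}diphenylsilane | C=CCC/C=C/C=C\CCCCCC[C@@H]1CC[C@@H]([C@H]2CC[C@H](CCO[Si](c3ccccc3)(c3ccccc3)C(C)(C)C)OO2)O1 | intermediate
31 | 2-[(3R,6R)-6-{(2S,5R)-5-[(7Z,9E)-tetradeca-7,9,13-trien-1-yl]oxolan-2-yl}-1,2-dioxan-3-yl]ethan-1-ol | C=CCC/C=C/C=C\CCCCCC[C@@H]1CC[C@@H]([C@H]2CC[C@H](CCO)OO2)O1 | intermediate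
32 | 2-[(3R,6R)-6-{(2S,5R)-5-[(7Z,9E)-tetradeca-7,9,13-trien-1-yl]oxolan-2-yl}-1,2-dioxan-3-yl]acetaldehyde | C=CCC/C=C/C=C\CCCCCC[C@@H]1CC[C@@H]([C@H]2CC[C@H](CC=O)OO2)O1 | intermediate
33 | 2-[(3R,6R)-6-{(2S,5R)-5-[(7Z,9E)-tetradeca-7,9,13-trien-1-yl]oxolan-2-yl}-1,2-dioxan-3-yl]acetic acid | C=CCC/C=C/C=C\CCCCCC[C@@H]1CC[C@@H]([C@H]2CC[C@H](CC(=O)O)OO2)O1 | target

## Step count and least certain steps

Total step count: 21. Longest linear sequence: 16 steps (steps 1–5, 10–14 and 16–21).

**Step 11 (key step).** Ring closure may be slow or incomplete, because both alkenes are allylic, oxygenated and flanked by bulky groups and the seven-membered ring must carry its two substituents trans. Prolonged heating then invites intermolecular metathesis and alkene migration by ruthenium hydride species. The fallback replaces metathesis by acetylide addition and semi-hydrogenation; it sets out from 12 and 7 and comes back at 18.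
- Ethynylmagnesium bromide is added to 12 to give rac-5-[(tert-butyldiphenylsilyl)oxy]pent-1-yn-3-ol F1.
- Lipase resolution as in step 9 leaves (3R)-5-[(tert-butyldiphenylsilyl)oxy]pent-1-yn-3-ol F2 as the unreacted alcohol.
- F2 is doubly deprotonated with EtMgBr and added to 7 precomplexed with MgBr2·OEt2, so that chelation should again give the threo carbinol: (1S,4R)-1-{(2S,5R)-5-[7-(benzyloxy)heptyl]oxolan-2-yl}-6-[(tert-butyldiphenylsilyl)oxy]hex-2-yne-1,4-diol F3.
- Semi-hydrogenation over Pd/CaCO3 poisoned with Pb(OAc)2 (quinoline, H2) gives (1S,2Z,4R)-1-{(2S,5R)-5-[7-(benzyloxy)heptyl]oxolan-2-yl}-6-[(tert-butyldiphenylsilyl)oxy]hex-2-ene-1,4-diol F4.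
- The cis-ene-diol is bridged with 15 and imidazole at high dilution to give 18.

**Step 19.** The secondary mesylates may eliminate, above all at C6 where the backside is hindered by the oxolane. The intermediate hydroperoxide or the product may fragment under base through loss of the C3 or C6 hydrogen, and the C1 silyl ether may be partly lost in alkaline methanol. The fallback separates the two displacements and avoids hydroxide; it sets out from 28 and comes back at 30.
- 28 is treated with 2-methoxypropan-2-yl hydroperoxide and CsOH in DMF, which should substitute the more accessible C3 mesylate with inversion and give the peroxyketal (1S,4R)-6-[(tert-butyldiphenylsilyl)oxy]-4-[(2-methoxypropan-2-yl)peroxy]-1-{(2S,5R)-5-[(7Z,9E)-tetradeca-7,9,13-trien-1-yl]oxolan-2-yl}hexyl methanesulfonate F5.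
- Aqueous acetic acid unmasks the hydroperoxide 29, now isolated.
- t-BuOK with 18-crown-6 in cold THF closes the ring onto C6 to give 30.

**Step 5.** Facial selectivity may be poor: the THF that comes with the Grignard solution competes for magnesium, so part of the aldehyde may react through the open, non-chelated pathway and give the erythro carbinol. The fallback corrects the wrong isomer by inversion instead of relying on the addition; it sets out from the crude product of step 5 (from 7) and comes back at 9.
- The epimer (1R)-1-{(2S,5R)-5-[7-(benzyloxy)heptyl]oxolan-2-yl}prop-2-en-1-ol F6 is separated.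
- Mitsunobu reaction (4-nitrobenzoic acid, PPh3, diisopropyl azodicarboxylate, THF, 0 °C) gives the inverted ester (1S)-1-{(2S,5R)-5-[7-(benzyloxy)heptyl]oxolan-2-yl}prop-2-en-1-yl 4-nitrobenzoate F7.
- Methanolysis with K2CO3 gives 9.

**Step 12.** The silicon bridge may be lost through acid traces on the catalyst, the allylic C–O bonds may be hydrogenolysed before the alkene is saturated, or debenzylation may stall in ethyl acetate. The fallback separates the two tasks and uses no metal surface; it sets out from 18 and comes back at 19.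
- Diimide reduction (2-nitrobenzenesulfonyl hydrazide, Et3N, CH2Cl2) saturates C4=C5 and gives (4S,7S)-4-{(2S,5R)-5-[7-(benzyloxy)heptyl]oxolan-2-yl}-7-{2-[(tert-butyldiphenylsilyl)oxy]ethyl}-2,2-di(propan-2-yl)-1,3,2-dioxasilepane F8.
- The benzyl ether is then removed oxidatively with DDQ under visible-light irradiation in buffered wet CH2Cl2 to give 19.

**Step 17.** The C1 silyl ether may be cleaved along with the bridge if the two silicon centres differ less in reactivity than expected. The fallback gives up the selective cleavage; it sets out from 26 and comes back at 27.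
- Excess Bu4NF in THF removes all silicon and gives (3S,6S)-6-{(2S,5R)-5-[(7Z,9E)-tetradeca-7,9,13-trien-1-yl]oxolan-2-yl}hexane-1,3,6-triol F9.
- The primary hydroxyl alone is re-silylated with TBDPSCl (1.05 equiv) and imidazole at −20 °C to give 27.

## Further compounds

F1 | step 11 | rac-5-[(tert-butyldiphenylsilyl)oxy]pent-1-yn-3-ol | C#CC(O)CCO[Si](c1ccccc1)(c1ccccc1)C(C)(C)C
F2 | step 11 | (3R)-5-[(tert-butyldiphenylsilyl)oxy]pent-1-yn-3-ol | O[C@@H](C#C)CCO[Si](c1ccccc1)(c1ccccc1)C(C)(C)C
F3 | step 11 | (1S,4R)-1-{(2S,5R)-5-[7-(benzyloxy)heptyl]oxolan-2-yl}-6-[(tert-butyldiphenylsilyl)oxy]hex-2-yne-1,4-diol | c1ccccc1COCCCCCCC[C@@H]2CC[C@@H]([C@@H](O)C#C[C@H](O)CCO[Si](c3ccccc3)(c3ccccc3)C(C)(C)C)O2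
F4 | step 11 | (1S,2Z,4R)-1-{(2S,5R)-5-[7-(benzyloxy)heptyl]oxolan-2-yl}-6-[(tert-butyldiphenylsilyl)oxy]hex-2-ene-1,4-diol | c1ccccc1COCCCCCCC[C@@H]2CC[C@@H]([C@@H](O)/C=C\[C@H](O)CCO[Si](c3ccccc3)(c3ccccc3)C(C)(C)C)O2
F5 | step 19 | (1S,4R)-6-[(tert-butyldiphenylsilyl)oxy]-4-[(2-methoxypropan-2-yl)peroxy]-1-{(2S,5R)-5-[(7Z,9E)-tetradeca-7,9,13-trien-1-yl]oxolan-2-yl}hexyl methanesulfonate | C=CCC/C=C/C=C\CCCCCC[C@@H]1CC[C@@H]([C@@H](OS(C)(=O)=O)CC[C@@H](OOC(C)(C)OC)CCO[Si](c2ccccc2)(c2ccccc2)C(C)(C)C)O1
F6 | step 5 | (1R)-1-{(2S,5R)-5-[7-(benzyloxy)heptyl]oxolan-2-yl}prop-2-en-1-ol | c1ccccc1COCCCCCCC[C@@H]2CC[C@@H]([C@@H](C=C)O)O2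
F7 | step 5 | (1S)-1-{(2S,5R)-5-[7-(benzyloxy)heptyl]oxolan-2-yl}prop-2-en-1-yl 4-nitrobenzoate | c1ccccc1COCCCCCCC[C@@H]2CC[C@@H]([C@H](C=C)OC(=O)c3ccc(cc3)[N+](=O)[O-])O2
F8 | step 12 | (4S,7S)-4-{(2S,5R)-5-[7-(benzyloxy)heptyl]oxolan-2-yl}-7-{2-[(tert-butyldiphenylsilyl)oxy]ethyl}-2,2-di(propan-2-yl)-1,3,2-dioxasilepane | c1ccccc1COCCCCCCC[C@@H]2CC[C@@H]([C@@H]3CC[C@@H](CCO[Si](c4ccccc4)(c4ccccc4)C(C)(C)C)O[Si](C(C)C)(C(C)C)O3)O2
F9 | step 17 | (3S,6S)-6-{(2S,5R)-5-[(7Z,9E)-tetradeca-7,9,13-trien-1-yl]oxolan-2-yl}hexane-1,3,6-triol | C=CCC/C=C/C=C\CCCCCC[C@@H]1CC[C@@H]([C@@H](O)CC[C@H](O)CCO)O1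
A1 | alternative 1 | (1S,2S,5Z)-2-[(tert-butyldimethylsilyl)oxy]cyclooct-5-en-1-ol | O[C@H]1CC/C=C\CC[C@@H]1O[Si](C)(C)C(C)(C)C
A2 | alternative 1 | (4S)-4-[(tert-butyldimethylsilyl)oxy]-4-[(2S)-5-hydroxyoxolan-2-yl]butanal (lactol carbon as a mixture) | OC1CC[C@@H]([C@@H](O[Si](C)(C)C(C)(C)C)CCC=O)O1
A3 | alternative 2 | (3S,6S)-1-[(tert-butyldimethylsilyl)oxy]-6-{(2S,5R)-5-[(7Z,9E)-tetradeca-7,9,13-trien-1-yl]oxolan-2-yl}hexane-3,6-diyl dimethanesulfonate | C=CCC/C=C/C=C\CCCCCC[C@@H]1CC[C@@H]([C@@H](OS(C)(=O)=O)CC[C@H](OS(C)(=O)=O)CCO[Si](C)(C)C(C)(C)C)O1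
A4 | alternative 2 | tert-butyldimethyl{2-[(3R,6R)-6-{(2S,5R)-5-[(7Z,9E)-tetradeca-7,9,13-trien-1-yl]oxolan-2-yl}-1,2-dioxan-3-yl]ethoxy}silane | C=CCC/C=C/C=C\CCCCCC[C@@H]1CC[C@@H]([C@H]2CC[C@H](CCO[Si](C)(C)C(C)(C)C)OO2)O1
A5 | alternative 3 | (4S)-1-diazo-4-(prop-2-en-1-yloxy)-5-[(tert-butyldiphenylsilyl)oxy]pentan-2-one | [N-]=[N+]=CC(=O)C[C@@H](CO[Si](c1ccccc1)(c1ccccc1)C(C)(C)C)OCC=C
A6 | alternative 3 | (2R,5S)-2-(prop-2-en-1-yl)-5-{[(tert-butyldiphenylsilyl)oxy]methyl}oxolan-3-one | C=CC[C@@H]1C(=O)C[C@@H](CO[Si](c2ccccc2)(c2ccccc2)C(C)(C)C)O1
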